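The cyclohexene of the target (C1 acyl, C2 dimethoxyphenyl, C3=C4, C5H2, C6 hydroxymethoxyphenyl) carries its three substituents 1,2-trans/1,6-cis. This pattern is exactly the all-equatorial arrangement of a 2-bromo-3,7-diarylcyclohept-4-enone whose ring carbonyl carbon is the future side-chain ketone. Methyl addition to that carbonyl and 1,2-shift of the benzylic ring carbon onto the brominated carbon (quasi-Favorskii, semipinacol) contracts the seven-membered ring to the cyclohexene, pushes the carbonyl carbon out as the acetyl group on C1 and sets C1 by inversion. The bromoketone comes from a rhodium-catalysed asymmetric conjugate arylation–bromination of a 7-arylcyclohepta-2,4-dienone.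

Key step: step 5

Remark: target ring atoms are numbered C1 (acyl), C2 (dimethoxyphenyl), C3=C4, C5, C6 (hydroxymethoxyphenyl); the β-diketone is drawn as its enol, as in the target formula; cyclohept-4-en-1-one 3 and the aryl Grignard solution 7 are taken as catalogue chemicals.

Step 1
Reactants: 1 4-bromo-2-methoxyphenol
Product: 2 (4-bromo-2-methoxyphenoxy)(tert-butyl)dimethylsilane
Conditions: TBSCl, imidazole, DMF, 23 °C
Reagents that add atoms: tert-butyldimethylsilyl chloride, CC(C)(C)[Si](C)(C)Cl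
Why: Standard O-silylation of a phenol masks the acidic OH for the later enolate and organometallic steps; no stereocentre is formed.

Step 2
Reactants: 3 cyclohept-4-en-1-one; 2 (4-bromo-2-methoxyphenoxy)(tert-butyl)dimethylsilane
Product: 4 2-[4-(tert-butyldimethylsilyloxy)-3-methoxyphenyl]cyclohept-4-en-1-one (racemic)
Conditions: Pd(OAc)2 (2 mol%), 2-dicyclohexylphosphino-2′-methylbiphenyl (4 mol%), K3PO4, toluene, 80 °C (3 in excess)
Reagents that add atoms: none
Why: Palladium-catalysed ketone α-arylation (Buchwald–Hartwig type) through the palladium enolate; the two α-positions of the symmetrical ketone are equivalent, so one constitutional isomer should form, and the new benzylic stereocentre is racemic and enolisable (it is set in step 4).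

Step 3
Reactants: 4 2-[4-(tert-butyldimethylsilyloxy)-3-methoxyphenyl]cyclohept-4-en-1-one
Product: 6 7-[4-(tert-butyldimethylsilyloxy)-3-methoxyphenyl]cyclohepta-2,4-dien-1-one (racemic), via silyl enol ether 5 (not isolated)
Conditions: LDA, TMSCl, THF, −78 °C; then Pd(OAc)2 (1.05 equiv), MeCN, 23 °C
Reagents that add atoms: none
Why: Kinetic deprotonation should remove a hydrogen from the unhindered α-CH2 rather than from the tertiary benzylic position, and Saegusa–Ito oxidation of the enol silane (β-hydride elimination toward the allylic CH2) gives the linearly conjugated dienone; the aryl-bearing centre stays racemic.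

Step 4
Reactants: 6 7-[4-(tert-butyldimethylsilyloxy)-3-methoxyphenyl]cyclohepta-2,4-dien-1-one; 7 (3,4-dimethoxyphenyl)magnesium bromide
Product: 10 (2R,3R,7R)-2-bromo-7-[4-(tert-butyldimethylsilyloxy)-3-methoxyphenyl]-3-(3,4-dimethoxyphenyl)cyclohept-4-en-1-one, via aryltitanium reagent 8 (not isolated), via silyl enol ether 9 (not isolated)
Conditions: 7, ClTi(OiPr)3, THF, −78 to 20 °C; then 6, [Rh(OH)((S)-binap)]2 (3 mol% Rh), THF, 20 °C; LiOiPr, TMSCl; NBS, THF, −78 °C; TsOH·H2O (10 mol%), MeCN, 23 °C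
Reagents that add atoms: N-bromosuccinimide, O=C1CCC(=O)N1Br
Why: Rhodium-catalysed asymmetric 1,4-addition of the aryltitanium reagent (Hayashi–Miyaura type; the aryl–rhodium species inserts the α,β-alkene and (S)-BINAP should set C3 in the sense known for cyclohept-2-enone) gives a regiodefined enolate that is kept as silyl enol ether 9, NBS then attacks C2 anti to the new aryl group (2,3-trans), and acid-mediated enolisation at the benzylic C7 lets both C7 epimers settle as the all-equatorial 2,7-cis isomer.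

Step 5
Reactants: 10 (2R,3R,7R)-2-bromo-7-[4-(tert-butyldimethylsilyloxy)-3-methoxyphenyl]-3-(3,4-dimethoxyphenyl)cyclohept-4-en-1-one
Product: 11 1-{(1S,2S,6S)-6-[4-(tert-butyldimethylsilyloxy)-3-methoxyphenyl]-2-(3,4-dimethoxyphenyl)cyclohex-3-en-1-yl}ethan-1-one
Conditions: MeLi, CeCl3 (1.05 equiv each), THF, −78 °C; then −78 to 23 °C
Reagents that add atoms: methyllithium, C[Li]
Why: The weakly basic organocerium reagent adds to the C1 carbonyl of 10 without removing the benzylic C7–H, and on warming the C1–C7 ring bond, antiperiplanar to the equatorial C2–Br bond, migrates from C1 to C2 as bromide leaves and the alkoxide collapses to the acetyl ketone (quasi-Favorskii/semipinacol rearrangement, the classical ring contraction of 2-halocycloalkanone adducts). No ring is closed by cyclisation: the cyclohexene arises by a 1,2-shift of a ring C–C bond that excises the former carbonyl carbon from the seven-membered ring (7 to 6 contraction). C1 of 11 is set by inversion at the bromine-bearing carbon, the migrating benzylic carbon (C6 of 11) keeps its configuration and the allylic aryl-bearing carbon (C2) is untouched, so the 2,3-trans/2,7-cis bromoketone should translate into the 1,2-trans/1,6-cis cyclohexene. The step needs ring-bond migration rather than methyl migration, epoxide closure or enolisation; the two equatorial aryl groups hold bromine equatorial, where only the ring bond is anti to it, and the electron-rich benzylic carbon is the best migrating group. Using 1.05 equivalents of the cerium reagent limits addition to the newly formed ketone.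

Step 6
Reactants: 12 (E)-3-(4-hydroxy-3-methoxyphenyl)prop-2-enoic acid (ferulic acid)
Product: 13 tert-butyldimethylsilyl (E)-3-[4-(tert-butyldimethylsilyloxy)-3-methoxyphenyl]prop-2-enoate
Conditions: TBSCl (2.5 equiv), imidazole, DMF, 23 °C
Reagents that add atoms: tert-butyldimethylsilyl chloride, CC(C)(C)[Si](C)(C)Cl
Why: Exhaustive silylation gives the aryl silyl ether and the silyl ester, the latter serving as a latent acid chloride; the (E)-alkene is untouched.

Step 7
Reactants: 11 1-{(1S,2S,6S)-6-[4-(tert-butyldimethylsilyloxy)-3-methoxyphenyl]-2-(3,4-dimethoxyphenyl)cyclohex-3-en-1-yl}ethan-1-one; 13 tert-butyldimethylsilyl (E)-3-[4-(tert-butyldimethylsilyloxy)-3-methoxyphenyl]prop-2-enoate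
Product: 15 (2Z,4E)-1-{(1S,2S,6S)-6-[4-(tert-butyldimethylsilyloxy)-3-methoxyphenyl]-2-(3,4-dimethoxyphenyl)cyclohex-3-en-1-yl}-5-[4-(tert-butyldimethylsilyloxy)-3-methoxyphenyl]-3-hydroxypenta-2,4-dien-1-one, via acid chloride 14 (not isolated)
Conditions: 13, (COCl)2, DMF (cat.), CH2Cl2, 0 °C, then concentration; 11, LiHMDS (2.2 equiv), THF, −78 °C; then 14, −78 to −20 °C; AcOH
Reagents that add atoms: none
Why: Oxalyl chloride/DMF converts the silyl ester into acid chloride 14, LiHMDS deprotonates the methyl group of 11 kinetically (the C1–H methine is flanked by two aryl-bearing carbons) and Claisen-type C-acylation gives the 1,3-diketone, which the second equivalent of base holds as its enolate so that C1 should not epimerise; no stereocentre is formed.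

Step 8
Reactants: 15 (2Z,4E)-1-{(1S,2S,6S)-6-[4-(tert-butyldimethylsilyloxy)-3-methoxyphenyl]-2-(3,4-dimethoxyphenyl)cyclohex-3-en-1-yl}-5-[4-(tert-butyldimethylsilyloxy)-3-methoxyphenyl]-3-hydroxypenta-2,4-dien-1-one
Product: 16 (2Z,4E)-1-[(1S,2S,6S)-2-(3,4-dimethoxyphenyl)-6-(4-hydroxy-3-methoxyphenyl)cyclohex-3-en-1-yl]-3-hydroxy-5-(4-hydroxy-3-methoxyphenyl)penta-2,4-dien-1-one (CNP0290899.2)
Conditions: TBAF, AcOH, THF, 0 °C
Reagents that add atoms: none
Why: Fluoride-induced cleavage of both aryl silyl ethers, buffered with acetic acid so that neither phenoxide nor diketonate basicity can epimerise C1 or trigger retro-Claisen cleavage; no stereocentre is touched.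

Compound list
1 | 4-bromo-2-methoxyphenol | Oc1ccc(Br)cc1OC | starting material
2 | (4-bromo-2-methoxyphenoxy)(tert-butyl)dimethylsilane | CC(C)(C)[Si](C)(C)Oc1ccc(Br)cc1OC | intermediate
3 | cyclohept-4-en-1-one | O=C1CCC=CCC1 | starting material
4 | 2-[4-(tert-butyldimethylsilyloxy)-3-methoxyphenyl]cyclohept-4-en-1-one (racemic) | O=C1CCC=CCC1c1ccc(O[Si](C)(C)C(C)(C)C)c(OC)c1 | intermediate
5 | ({7-[4-(tert-butyldimethylsilyloxy)-3-methoxyphenyl]cyclohepta-1,4-dien-1-yl}oxy)trimethylsilane (racemic) | C[Si](C)(C)OC1=CCC=CCC1c1ccc(O[Si](C)(C)C(C)(C)C)c(OC)c1 | intermediate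
6 | 7-[4-(tert-butyldimethylsilyloxy)-3-methoxyphenyl]cyclohepta-2,4-dien-1-one (racemic) | O=C1C=CC=CCC1c1ccc(O[Si](C)(C)C(C)(C)C)c(OC)c1 | intermediate
7 | (3,4-dimethoxyphenyl)magnesium bromide | COc1ccc([Mg]Br)cc1OC | starting material
8 | (3,4-dimethoxyphenyl)tri(propan-2-yloxy)titanium | COc1ccc([Ti](OC(C)C)(OC(C)C)OC(C)C)cc1OC | intermediate
9 | ({(3S)-7-[4-(tert-butyldimethylsilyloxy)-3-methoxyphenyl]-3-(3,4-dimethoxyphenyl)cyclohepta-1,4-dien-1-yl}oxy)trimethylsilane (both C7 epimers) | C[Si](C)(C)OC1=C[C@@H](c2ccc(OC)c(OC)c2)C=CCC1c1ccc(O[Si](C)(C)C(C)(C)C)c(OC)c1 | intermediate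
10 | (2R,3R,7R)-2-bromo-7-[4-(tert-butyldimethylsilyloxy)-3-methoxyphenyl]-3-(3,4-dimethoxyphenyl)cyclohept-4-en-1-one | O=C1[C@H](Br)[C@@H](c2ccc(OC)c(OC)c2)C=CC[C@@H]1c1ccc(O[Si](C)(C)C(C)(C)C)c(OC)c1 | intermediate
11 | 1-{(1S,2S,6S)-6-[4-(tert-butyldimethylsilyloxy)-3-methoxyphenyl]-2-(3,4-dimethoxyphenyl)cyclohex-3-en-1-yl}ethan-1-one | CC(=O)[C@@H]1[C@@H](c2ccc(OC)c(OC)c2)C=CC[C@@H]1c1ccc(O[Si](C)(C)C(C)(C)C)c(OC)c1 | intermediate
12 | (E)-3-(4-hydroxy-3-methoxyphenyl)prop-2-enoic acid (ferulic acid) | COc1cc(/C=C/C(=O)O)ccc1O | starting material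
13 | tert-butyldimethylsilyl (E)-3-[4-(tert-butyldimethylsilyloxy)-3-methoxyphenyl]prop-2-enoate | COc1cc(/C=C/C(=O)O[Si](C)(C)C(C)(C)C)ccc1O[Si](C)(C)C(C)(C)C | intermediate
14 | (E)-3-[4-(tert-butyldimethylsilyloxy)-3-methoxyphenyl]prop-2-enoyl chloride | COc1cc(/C=C/C(Cl)=O)ccc1O[Si](C)(C)C(C)(C)C | intermediate
15 | (2Z,4E)-1-{(1S,2S,6S)-6-[4-(tert-butyldimethylsilyloxy)-3-methoxyphenyl]-2-(3,4-dimethoxyphenyl)cyclohex-3-en-1-yl}-5-[4-(tert-butyldimethylsilyloxy)-3-methoxyphenyl]-3-hydroxypenta-2,4-dien-1-one | COc1cc(/C=C/C(O)=C/C(=O)[C@@H]2[C@@H](c3ccc(OC)c(OC)c3)C=CC[C@@H]2c2ccc(O[Si](C)(C)C(C)(C)C)c(OC)c2)ccc1O[Si](C)(C)C(C)(C)C | intermediate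
16 | (2Z,4E)-1-[(1S,2S,6S)-2-(3,4-dimethoxyphenyl)-6-(4-hydroxy-3-methoxyphenyl)cyclohex-3-en-1-yl]-3-hydroxy-5-(4-hydroxy-3-methoxyphenyl)penta-2,4-dien-1-one | COc1cc(/C=C/C(O)=C/C(=O)[C@@H]2[C@@H](c3ccc(OC)c(OC)c3)C=CC[C@@H]2c2ccc(O)c(OC)c2)ccc1O | target

Total step count: 8
Longest linear sequence: 7 steps (1, 2, 3, 4, 5, 7, 8)

Steps most likely to fail

Step 4. The aryl–rhodium species may add to the δ-carbon of the cisoid dienone (1,6-addition) or with low enantioselectivity, the titanium enolate may be trapped incompletely, and the C7 equilibrium may not lie far enough on the all-equatorial side. The fallback builds the aryl-bearing stereocentre on an acyclic precursor, with no dienone present; it sets out from aryl bromide 2 and comes back at silyl enol ether 9. Palladium-catalysed mono-α-arylation of acetone with 2 ([Pd(cinnamyl)Cl]2, Mor-DalPhos, Cs2CO3, acetone) gives 1-[4-(tert-butyldimethylsilyloxy)-3-methoxyphenyl]propan-2-one F1. Benzylic allylation (NaH, allyl bromide, THF) gives 3-[4-(tert-butyldimethylsilyloxy)-3-methoxyphenyl]hex-5-en-2-one F2. Its less substituted pyrrolidine enamine F3 (pyrrolidine, TiCl4) undergoes iridium-catalysed branched-selective allylic alkylation ([Ir(cod)Cl]2, chiral phosphoramidite) with (E)-3-(3,4-dimethoxyphenyl)allyl methyl carbonate F4, itself made from commercial 3,4-dimethoxycinnamyl alcohol and methyl chloroformate. Hydrolysis gives (7R)-7-(3,4-dimethoxyphenyl)-4-[4-(tert-butyldimethylsilyloxy)-3-methoxyphenyl]nona-1,8-dien-5-one F5, with the aryl-bearing stereocentre set by the ligand. Ring-closing metathesis with second-generation Grubbs catalyst gives (3R)-3-(3,4-dimethoxyphenyl)-7-[4-(tert-butyldimethylsilyloxy)-3-methoxyphenyl]cyclohept-4-en-1-one F6. Kinetic silylation (LiTMP, TMSCl, −78 °C) at the CH2 next to the aryl-bearing carbon gives 9, which is brominated and equilibrated as in step 4.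

Step 5. The organometallic may deprotonate the benzylic α-hydrogen instead of adding, the alkoxide may close to an epoxide, or the methyl group may migrate in place of the ring bond. The fallback uses hydride instead of a carbon nucleophile, a halophile-induced shift, and adds the side-chain carbon afterwards; it sets out from 10 and comes back at 11. Luche reduction (NaBH4, CeCl3·7H2O, MeOH, −40 °C) gives (2R,3R,7R)-2-bromo-7-[4-(tert-butyldimethylsilyloxy)-3-methoxyphenyl]-3-(3,4-dimethoxyphenyl)cyclohept-4-en-1-ol F7. Silver-assisted semipinacol rearrangement (AgBF4, CH2Cl2) with migration of the same ring bond gives (1S,2S,6S)-6-[4-(tert-butyldimethylsilyloxy)-3-methoxyphenyl]-2-(3,4-dimethoxyphenyl)cyclohex-3-ene-1-carbaldehyde F8. Addition of MeMgBr at −78 °C gives 1-{(1S,2S,6S)-6-[4-(tert-butyldimethylsilyloxy)-3-methoxyphenyl]-2-(3,4-dimethoxyphenyl)cyclohex-3-en-1-yl}ethan-1-ol F9, and Dess–Martin oxidation gives 11.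

Step 3. Enolisation may occur toward the benzylic carbon, or the dienone may be oxidised further to the tropone. The fallback reverses the order so that the oxidation is done on the symmetrical ketone; it sets out from 3 and comes back at 6. Silylation of 3 (LDA, TMSCl) gives (cyclohepta-1,4-dien-1-yloxy)trimethylsilane F10, and Saegusa–Ito oxidation with Pd(OAc)2 gives cyclohepta-2,4-dien-1-one F11. Its kinetic cross-conjugated lithium enolate (LDA, −78 °C) is transmetallated with ZnCl2 and arylated with 2 (Pd(dba)2, P(tBu)3, Negishi-type enolate arylation) to give 6.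

Further compounds
F1 | step 4 | 1-[4-(tert-butyldimethylsilyloxy)-3-methoxyphenyl]propan-2-one | CC(=O)Cc1ccc(O[Si](C)(C)C(C)(C)C)c(OC)c1
F2 | step 4 | 3-[4-(tert-butyldimethylsilyloxy)-3-methoxyphenyl]hex-5-en-2-one (racemic) | CC(=O)C(CC=C)c1ccc(O[Si](C)(C)C(C)(C)C)c(OC)c1
F3 | step 4 | 1-{3-[4-(tert-butyldimethylsilyloxy)-3-methoxyphenyl]hexa-1,5-dien-2-yl}pyrrolidine (racemic) | C=C(N1CCCC1)C(CC=C)c1ccc(O[Si](C)(C)C(C)(C)C)c(OC)c1
F4 | step 4 | (E)-3-(3,4-dimethoxyphenyl)allyl methyl carbonate | COC(=O)OC/C=C/c1ccc(OC)c(OC)c1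
F5 | step 4 | (7R)-7-(3,4-dimethoxyphenyl)-4-[4-(tert-butyldimethylsilyloxy)-3-methoxyphenyl]nona-1,8-dien-5-one (C4 epimers) | C=CCC(c1ccc(O[Si](C)(C)C(C)(C)C)c(OC)c1)C(=O)C[C@@H](c1ccc(OC)c(OC)c1)C=C
F6 | step 4 | (3R)-3-(3,4-dimethoxyphenyl)-7-[4-(tert-butyldimethylsilyloxy)-3-methoxyphenyl]cyclohept-4-en-1-one (C7 epimers) | O=C1C[C@@H](c2ccc(OC)c(OC)c2)C=CCC1c1ccc(O[Si](C)(C)C(C)(C)C)c(OC)c1
F7 | step 5 | (2R,3R,7R)-2-bromo-7-[4-(tert-butyldimethylsilyloxy)-3-methoxyphenyl]-3-(3,4-dimethoxyphenyl)cyclohept-4-en-1-ol (C1 epimers) | OC1[C@H](Br)[C@@H](c2ccc(OC)c(OC)c2)C=CC[C@@H]1c1ccc(O[Si](C)(C)C(C)(C)C)c(OC)c1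
F8 | step 5 | (1S,2S,6S)-6-[4-(tert-butyldimethylsilyloxy)-3-methoxyphenyl]-2-(3,4-dimethoxyphenyl)cyclohex-3-ene-1-carbaldehyde | O=C[C@@H]1[C@@H](c2ccc(OC)c(OC)c2)C=CC[C@@H]1c1ccc(O[Si](C)(C)C(C)(C)C)c(OC)c1
F9 | step 5 | 1-{(1S,2S,6S)-6-[4-(tert-butyldimethylsilyloxy)-3-methoxyphenyl]-2-(3,4-dimethoxyphenyl)cyclohex-3-en-1-yl}ethan-1-ol (carbinol epimers) | CC(O)[C@@H]1[C@@H](c2ccc(OC)c(OC)c2)C=CC[C@@H]1c1ccc(O[Si](C)(C)C(C)(C)C)c(OC)c1
F10 | step 3 | (cyclohepta-1,4-dien-1-yloxy)trimethylsilane | C[Si](C)(C)OC1=CCC=CCC1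
F11 | step 3 | cyclohepta-2,4-dien-1-one | O=C1C=CC=CCC1
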